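## Conventions and remarks

- Oxolane ring atoms: O1, C2–C5. Ring B is the aryl group on C2, ring C the aryl group on C5. Rings A and D are the 3,4-dimethoxyphenyl rings of the arms on ring B and ring C. C7/C8 are the carbinol and ether carbons of the arm on ring B; C7′/C8′ those of the arm on ring C.
- TIPS = tri(propan-2-yl)silyl. ArR = 4-{[(1R,2R)-1-(3,4-dimethoxyphenyl)-1-(TIPS-oxy)propan-2-yl]oxy}-3-methoxyphenyl; ArS = the mirror-image (1S,2S) group.
- Remark: the C7/C7′ hydroxyls are carried as TIPS ethers, because a bulky silyl ether is expected to tolerate the triflate Lewis acid of step 14 and the hot chloride of step 15 better than a smaller one.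
- Remark: reagents 5, 17 and 19 are taken as purchasable.
- Remark: the sense of induction of the bis(oxazoline) ligand in step 13 is assumed, not derived; it is to be assigned on (E)-anethole, and the antipode that gives the (2S,3R) series is used.

## Analysis of the target

Compound 27 is a 2,5-diaryl-3,4-dimethyloxolane. Rings B and C each carry, para to the ring carbon and next to a methoxy group, an ether-linked 1-(3,4-dimethoxyphenyl)-1-hydroxypropan-2-yl arm. There are eight stereocenters. The ring is (2S,3S,4S,5R): the aryl groups are 2,5-cis, the C3 methyl is trans to both the C2 aryl and the C4 methyl, and the C4 methyl is cis to the C5 aryl. Both arms are threo, but they are enantiomeric to each other: (7R,8R) on ring B and (7S,8S) on ring C. Because the core is unsymmetrical (2,3-trans but 4,5-cis), the two halves are not interchangeable, and the arm stereocenters are too far from the ring to steer it. The C2–O1 and C5–O1 bonds are benzylic ethers para to an alkoxy group, and C7/C7′ are benzylic carbinols on veratryl rings; all four ionize under protic or strong Lewis acids. This rules out acidic deprotection and limits the acid strength usable for ring formation. The strategy rests on two features. C5 (benzylic, oxygen-bearing) and C3 are 1,3-related through C4. C3 is also the only ring carbon whose substituent is trans to both neighbours, so it can pass through a geminal diester and be corrected by equilibration. C5–C4–C3 can therefore come from an aryl cyclopropane-1,1-diester and C2–O1 from an aldehyde.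

## Retrosynthetic reasoning

**27 to 26.** The two O–Si bonds are cut last. The benzylic hydroxyls would be sulfonylated or ionized in the closing steps, and fluoride is the only unmasking that avoids acid at C2, C5, C7 and C7′.

**26 back to 21 (through 25, 24, 23, 22).** The C3 methyl is traced to CH2OMs, CH2OH and CO2Me, and the C3 hydrogen to a second ester lost as CO2. This leads to the geminal diester 21. The cut is placed at C3 because the required orientation there is the thermodynamic one: the kinetic mixture 22 can be equilibrated to 23. The gain is that C3 is not a stereocenter in the ring-forming step.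

**21 to 20 and 10 (key disconnection).** O1–C5 and C2–C3 are cut together. C5 can stabilize positive charge and C3, as a malonate, negative charge, so the C5–C4–C3 unit is a donor–acceptor cyclopropane (20), and the aldehyde 10 supplies C2 and O1. The cut splits the molecule into two halves of similar size, each carrying one arm. The forward reaction must substitute at the donor carbon with inversion, so that the trans aryl/methyl pair of 20 becomes the 4,5-cis pair. It must also close 2,5-cis and leave the benzylic silyl ethers untouched.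

**20 to 18 and 19; 18 to 16 and 17.** The two cyclopropane bonds to the malonate carbon are cut, giving an (E)-propenylarene (18) and a malonate carbene source (19). The alkene geometry fixes trans, and a chiral copper catalyst fixes the absolute sense. Introducing the methyl group by deoxygenating an oxygenated carbon on the three-membered ring was rejected. Radical or cationic intermediates next to a donor–acceptor cyclopropane open the ring. The propenyl group is attached to the aryl bromide 16 with the alkenylboronate 17, which secures pure (E) geometry.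

**10 to 8 (through 9).** The formyl group is introduced last on the ring B half, from the aryl bromide via the aryllithium. An aldehyde would not survive the organomagnesium and hydride steps that build the arm, and this lets both halves diverge from the same type of aryl bromide.

**8 and 16 back to 1, 2, 11 and 5.** In each arm the C7–ring A (or D) bond is cut to an acyl electrophile and the aryl Grignard 5 (via 6/14 and 4/13). The C8–O–aryl bond is cut to the phenol 1 and a lactate (2 or 11, via 3/12). C8 then comes from the chiral pool with predictable inversion, and C7 follows by 1,2-induction from C8. The silyl group is put on only after the C8 aryl ether exists. A route that joined a preformed vicinal silyloxy alkoxide to the arene would risk 1,2-silyl migration; this order avoids it. One five-step sequence is run in both enantiomeric series.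

## Alternatives that were turned down

The alternatives' compounds are shown with tert-butyldimethylsilyl ethers; the choice of silyl group does not change the arguments.

**Alternative 1: acetalization, Prins closure and pinacol shift.**
- Disconnection: O1–C2, C2–C3 and C4–C5, to aldehyde A2 and the threo (E)-allylic diol A1.
- Forward key step: the two condense to an oxocarbenium ion, a tin Lewis acid drives closure to a six-membered cation, and a 1,2-shift contracts it to the oxolane A3 with a formyl group on C4.
- For it: three bonds, the ring and all four ring stereocenters form in one flask, the highest bond count of the three strategies. Formyl to methyl needs no decarboxylation, so the tail is shorter than here.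
- Against it: the migrating carbon (the future C5) is a para-alkoxybenzylic carbinol carbon. Under a stoichiometric strong Lewis acid its C–O bond can ionize, which would scramble C5 and endanger the silyl ethers. The formyl-bearing C4 must stay cis to the C5 aryl, so an epimerizable center sits in an orientation with no clear thermodynamic preference. A1 needs two further contiguous stereocenters on the arm-bearing arene, one of which is destroyed.
- Comparison: the chosen route places its only epimerizable center at C3, where the required orientation is the thermodynamic minimum, and uses a catalytic, milder Lewis acid.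

**Alternative 2: photochemical ring contraction of a pyranone.**
- Disconnection: C3–C4, by contraction of the 2,6-cis-diaryl-3-methyl-5-diazo-pyranone A4.
- Forward key step: irradiation in an alcohol expels nitrogen, the methyl-bearing ring carbon migrates to the carbene carbon, and the ketene is trapped as the C4 ester A5.
- For it: in the six-membered precursor the 2,6-cis aryl groups and the 3-methyl group are all equatorial, so three of the four ring relationships can be secured by equilibration. The key step is neutral, with no Lewis acid near the benzylic ethers. On that point it is gentler than the chosen annulation.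
- Against it: C4 is created by protonation of the ketene-derived enol, without control, and again has to end cis to the C5 aryl. The contraction joins nothing, so the convergent union must be solved earlier in building the pyranone. Diazo transfer next to a benzylic ether carbon adds steps. The carbene can divert by hydrogen shift or C–H insertion, and the electron-rich aryl benzylic ethers absorb in the ultraviolet.
- Comparison: the ester-to-methyl tail is as long as here and the front end is longer. The chosen route offers stereospecific transfer to C4/C5 instead of an uncontrolled protonation.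

Key step: step 14

## Route

Step 1
Reactants: 1 4-bromo-2-methoxyphenol; 2 ethyl (S)-lactate
Product: 3 ethyl (2R)-2-(4-bromo-2-methoxyphenoxy)propanoate
Conditions: PPh3, DIAD, THF, 0 °C → rt
Reagents that add atoms: none
Why: Mitsunobu etherification; the phenoxide displaces the activated lactate oxygen in an SN2 step, so C8 is inverted cleanly from S to R, and no base is present that could enolize the ester.

Step 2
Reactants: 3
Product: 4 (2R)-2-(4-bromo-2-methoxyphenoxy)-N-methoxy-N-methylpropanamide
Conditions: MeNH(OMe)·HCl, i-PrMgCl, THF, −20 °C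
Reagents that add atoms: N,O-dimethylhydroxylamine hydrochloride, CNOC.Cl
Why: Weinreb amide formation by acyl substitution with the magnesium amide made in the flask; at −20 °C attack at the ester carbonyl should be faster than removal of the C8 hydrogen, so the stereocenter is kept.

Step 3
Reactants: 4; 5 (3,4-dimethoxyphenyl)magnesium bromide
Product: 6 (2R)-2-(4-bromo-2-methoxyphenoxy)-1-(3,4-dimethoxyphenyl)propan-1-one
Conditions: THF, −20 → 0 °C; aq. NH4Cl
Reagents that add atoms: none
Why: Weinreb ketone synthesis; the magnesium-chelated tetrahedral adduct stops at single addition and releases the base-sensitive α-aryloxy ketone only on acidic quench, and the aryl bromide does not exchange with an aryl Grignard reagent at this temperature.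

Step 4
Reactants: 6
Product: 7 (1R,2R)-2-(4-bromo-2-methoxyphenoxy)-1-(3,4-dimethoxyphenyl)propan-1-ol (threo)
Conditions: BH4− on quaternary ammonium resin (Amberlite IRA-400), MeOH, 0 °C
Reagents that add atoms: none
Why: Substrate-controlled 1,2-induction (Felkin–Anh, polar model); without a chelating cation the C8–OAr bond lies anti to the incoming hydride, which passes the C8 hydrogen and should give the threo (1R,2R) carbinol, the erythro isomer being removed by chromatography.

Step 5
Reactants: 7
Product: 8 ArR–Br, {[(1R,2R)-2-(4-bromo-2-methoxyphenoxy)-1-(3,4-dimethoxyphenyl)propyl]oxy}tri(propan-2-yl)silane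
Conditions: TIPSOTf, 2,6-lutidine, CH2Cl2, 0 °C → rt
Reagents that add atoms: triisopropylsilyl trifluoromethanesulfonate, CC(C)[Si](C(C)C)(C(C)C)OS(=O)(=O)C(F)(F)F
Why: Silylation of a hindered secondary benzylic alcohol with a silyl triflate and a non-nucleophilic base; the C8 ether is already in place, so no silyl migration is possible.

Step 6
Reactants: 8
Product: 10 ArR–CHO, 4-{[(1R,2R)-1-(3,4-dimethoxyphenyl)-1-(TIPS-oxy)propan-2-yl]oxy}-3-methoxybenzaldehyde, via aryllithium 9 (not isolated)
Conditions: n-BuLi, THF, −78 °C; DMF; aq. NH4Cl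
Reagents that add atoms: N,N-dimethylformamide, CN(C)C=O
Why: Bromine–lithium exchange followed by formylation of the aryllithium (Bouveault-type); at −78 °C exchange should be faster than ortho-lithiation or attack at silicon.

Step 7
Reactants: 1 4-bromo-2-methoxyphenol; 11 methyl (R)-lactate
Product: 12 methyl (2S)-2-(4-bromo-2-methoxyphenoxy)propanoate
Conditions: PPh3, DIAD, THF, 0 °C → rt
Reagents that add atoms: none
Why: Mitsunobu etherification as in step 1, in the enantiomeric series; inversion converts R into S at C8′.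

Step 8
Reactants: 12
Product: 13 (2S)-2-(4-bromo-2-methoxyphenoxy)-N-methoxy-N-methylpropanamide
Conditions: MeNH(OMe)·HCl, i-PrMgCl, THF, −20 °C
Reagents that add atoms: N,O-dimethylhydroxylamine hydrochloride, CNOC.Cl
Why: Weinreb amide formation as in step 2.

Step 9
Reactants: 13; 5 (3,4-dimethoxyphenyl)magnesium bromide
Product: 14 (2S)-2-(4-bromo-2-methoxyphenoxy)-1-(3,4-dimethoxyphenyl)propan-1-one
Conditions: THF, −20 → 0 °C; aq. NH4Cl
Reagents that add atoms: none
Why: Weinreb ketone synthesis as in step 3.

Step 10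
Reactants: 14
Product: 15 (1S,2S)-2-(4-bromo-2-methoxyphenoxy)-1-(3,4-dimethoxyphenyl)propan-1-ol (threo)
Conditions: BH4− on quaternary ammonium resin (Amberlite IRA-400), MeOH, 0 °C
Reagents that add atoms: none
Why: Felkin–Anh reduction as in step 4; the (2S) ketone should give the (1S,2S) carbinol.

Step 11
Reactants: 15
Product: 16 ArS–Br, {[(1S,2S)-2-(4-bromo-2-methoxyphenoxy)-1-(3,4-dimethoxyphenyl)propyl]oxy}tri(propan-2-yl)silane
Conditions: TIPSOTf, 2,6-lutidine, CH2Cl2, 0 °C → rt
Reagents that add atoms: triisopropylsilyl trifluoromethanesulfonate, CC(C)[Si](C(C)C)(C(C)C)OS(=O)(=O)C(F)(F)F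
Why: Silylation as in step 5.

Step 12
Reactants: 16; 17 4,4,5,5-tetramethyl-2-[(1E)-prop-1-en-1-yl]-1,3,2-dioxaborolane
Product: 18 ArS–CH=CH–CH3 with (E) geometry, 1-ArS-(1E)-prop-1-ene
Conditions: Pd(dppf)Cl2 (5 mol %), K2CO3, 1,4-dioxane/H2O, 80 °C
Reagents that add atoms: none
Why: Suzuki–Miyaura coupling; transmetalation and reductive elimination retain the alkene geometry, so the (E)-propenyl group is transferred intact.

Step 13
Reactants: 18; 19 phenyliodonium bis(methoxycarbonyl)methanide
Product: 20 dimethyl (2S,3R)-2-ArS-3-methylcyclopropane-1,1-dicarboxylate (aryl and methyl trans)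
Conditions: [Cu(MeCN)4]PF6 (10 mol %), side-arm indane-bis(oxazoline) ligand (12 mol %), 4 Å MS, toluene, 0 °C
Reagents that add atoms: none
Why: Copper-carbenoid cyclopropanation of an aryl alkene with a malonate-derived iodonium ylide; the concerted addition keeps the (E) geometry as trans, and the chiral bis(oxazoline) selects the alkene face, which should give the (2S,3R) isomer.

Step 14
Reactants: 20; 10 ArR–CHO
Product: 21 dimethyl (2R,4S,5R)-2-ArR-5-ArS-4-methyloxolane-3,3-dicarboxylate (2,5-cis, 4,5-cis)
Conditions: Sn(OTf)2 (10–20 mol %), CH2Cl2, −20 → 0 °C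
Reagents that add atoms: none
Why: Sn(OTf)2 chelates the two ester carbonyls of 20 and polarizes the bond between the aryl-bearing carbon and the malonate carbon. The carbonyl oxygen of 10 then attacks the aryl-bearing carbon anti to the departing malonate carbon, an SN2-like substitution on an intimate ion pair that forms O1–C5 with inversion. The oxocarbenium and tin enolate so formed collapse by aldol-type C2–C3 bond formation, a 5-(enolexo)-endo-trig closure that is accessible because the acceptor is a cationic C=O π-system held in an envelope. The closest known reaction type is the Lewis-acid-catalysed [3+2] annulation of 2-arylcyclopropane-1,1-diesters, including trans-2,3-disubstituted ones, with aryl aldehydes to 2,5-cis-oxolanes. C5 is controlled by the configuration of the donor carbon of 20 through stereospecific inversion. C4 is carried over untouched, so the trans aryl/methyl pair becomes 4,5-cis. C2 is set in the closure, where both aryl groups take pseudo-equatorial positions of the envelope and end 2,5-cis. The step needs substitution to outrun ionization at the electron-rich benzylic carbon and needs the silyl ethers to survive; a catalytic mild triflate at or below 0 °C, an excess of the nucleophilic electron-rich aldehyde, the poorly coordinating TIPS ethers and a prompt quench should secure this.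

Step 15
Reactants: 21
Product: 22 methyl (2S,4S,5R)-2-ArR-5-ArS-4-methyloxolane-3-carboxylate, mixture of C3 epimers
Conditions: NaCl, H2O, DMSO, 150 °C
Reagents that add atoms: none
Why: Krapcho dealkoxycarbonylation; chloride attacks an ester methyl group, the carboxylate loses CO2 and water protonates the ester enolate, mainly from the face away from the C2 aryl and C4 methyl, so a C3 mixture rich in the cis isomer is expected.

Step 16
Reactants: 22
Product: 23 methyl (2S,3S,4S,5R)-2-ArR-5-ArS-4-methyloxolane-3-carboxylate (ester trans to C2 aryl and C4 methyl)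
Conditions: NaOMe, MeOH, rt
Reagents that add atoms: none
Why: Base-mediated epimerization through the ester enolate; only C3 is acidic, and the isomer with the ester trans to both neighbours is the thermodynamic product.

Step 17
Reactants: 23
Product: 24 [(2S,3R,4S,5R)-2-ArR-5-ArS-4-methyloxolan-3-yl]methanol
Conditions: LiAlH4, THF, 0 °C
Reagents that add atoms: none
Why: Hydride reduction of the ester to the primary alcohol; silyl ethers, aryl ethers and the oxolane are inert, and no stereocenter is touched.

Step 18
Reactants: 24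
Product: 25 [(2S,3R,4S,5R)-2-ArR-5-ArS-4-methyloxolan-3-yl]methyl methanesulfonate
Conditions: MsCl, Et3N, CH2Cl2, 0 °C
Reagents that add atoms: methanesulfonyl chloride, CS(=O)(=O)Cl
Why: Mesylation of the only free hydroxyl, a primary one.

Step 19
Reactants: 25
Product: 26 (2S,3S,4S,5R)-2-ArR-5-ArS-3,4-dimethyloxolane
Conditions: LiEt3BH, THF, 0 °C → rt
Reagents that add atoms: none
Why: SN2 displacement of a primary mesylate by hydride, which turns CH2OMs into the C3 methyl group without touching the adjacent stereocenters.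

Step 20
Reactants: 26
Product: 27 (1R,2R)-1-(3,4-dimethoxyphenyl)-2-{4-[(2S,3S,4S,5R)-5-(4-{[(1S,2S)-1-(3,4-dimethoxyphenyl)-1-hydroxypropan-2-yl]oxy}-3-methoxyphenyl)-3,4-dimethyloxolan-2-yl]-2-methoxyphenoxy}propan-1-ol
Conditions: TBAF, THF, rt
Reagents that add atoms: none
Why: Fluoride-mediated cleavage of both silyl ethers; the medium is not acidic, so C2, C5, C7 and C7′ cannot ionize.

## Compound list

1 | 4-bromo-2-methoxyphenol | COc1cc(Br)ccc1O | starting material
2 | ethyl (S)-lactate | C[C@H](O)C(=O)OCC | starting material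
3 | ethyl (2R)-2-(4-bromo-2-methoxyphenoxy)propanoate | C[C@@H](Oc1ccc(Br)cc1OC)C(=O)OCC | intermediate
4 | (2R)-2-(4-bromo-2-methoxyphenoxy)-N-methoxy-N-methylpropanamide | C[C@@H](Oc1ccc(Br)cc1OC)C(=O)N(C)OC | intermediate
5 | (3,4-dimethoxyphenyl)magnesium bromide | COc1ccc([Mg]Br)cc1OC | starting material
6 | (2R)-2-(4-bromo-2-methoxyphenoxy)-1-(3,4-dimethoxyphenyl)propan-1-one | C[C@@H](Oc1ccc(Br)cc1OC)C(=O)c1ccc(OC)c(OC)c1 | intermediate
7 | (1R,2R)-2-(4-bromo-2-methoxyphenoxy)-1-(3,4-dimethoxyphenyl)propan-1-ol | COc1ccc([C@@H](O)[C@@H](C)Oc2ccc(Br)cc2OC)cc1OC | intermediate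
8 | ArR–Br, TIPS ether of 7 | COc1ccc([C@@H](O[Si](C(C)C)(C(C)C)C(C)C)[C@@H](C)Oc2ccc(Br)cc2OC)cc1OC | intermediate
9 | ArR–Li, aryllithium from 8 | COc1ccc([C@@H](O[Si](C(C)C)(C(C)C)C(C)C)[C@@H](C)Oc2ccc([Li])cc2OC)cc1OC | intermediate
10 | ArR–CHO, 4-{[(1R,2R)-1-(3,4-dimethoxyphenyl)-1-(TIPS-oxy)propan-2-yl]oxy}-3-methoxybenzaldehyde | COc1ccc([C@@H](O[Si](C(C)C)(C(C)C)C(C)C)[C@@H](C)Oc2ccc(C=O)cc2OC)cc1OC | intermediate
11 | methyl (R)-lactate | C[C@@H](O)C(=O)OC | starting material
12 | methyl (2S)-2-(4-bromo-2-methoxyphenoxy)propanoate | C[C@H](Oc1ccc(Br)cc1OC)C(=O)OC | intermediate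
13 | (2S)-2-(4-bromo-2-methoxyphenoxy)-N-methoxy-N-methylpropanamide | C[C@H](Oc1ccc(Br)cc1OC)C(=O)N(C)OC | intermediate
14 | (2S)-2-(4-bromo-2-methoxyphenoxy)-1-(3,4-dimethoxyphenyl)propan-1-one | C[C@H](Oc1ccc(Br)cc1OC)C(=O)c1ccc(OC)c(OC)c1 | intermediate
15 | (1S,2S)-2-(4-bromo-2-methoxyphenoxy)-1-(3,4-dimethoxyphenyl)propan-1-ol | COc1ccc([C@H](O)[C@H](C)Oc2ccc(Br)cc2OC)cc1OC | intermediate
16 | ArS–Br, TIPS ether of 15 | COc1ccc([C@H](O[Si](C(C)C)(C(C)C)C(C)C)[C@H](C)Oc2ccc(Br)cc2OC)cc1OC | intermediate
17 | 4,4,5,5-tetramethyl-2-[(1E)-prop-1-en-1-yl]-1,3,2-dioxaborolane | C/C=C/B1OC(C)(C)C(C)(C)O1 | starting material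
18 | 1-ArS-(1E)-prop-1-ene | COc1ccc([C@H](O[Si](C(C)C)(C(C)C)C(C)C)[C@H](C)Oc2ccc(/C=C/C)cc2OC)cc1OC | intermediate
19 | phenyliodonium bis(methoxycarbonyl)methanide | COC(=O)[C-](C(=O)OC)[I+]c1ccccc1 | starting material
20 | dimethyl (2S,3R)-2-ArS-3-methylcyclopropane-1,1-dicarboxylate | COC(=O)C1(C(=O)OC)[C@H](C)[C@H]1c1ccc(O[C@@H](C)[C@@H](O[Si](C(C)C)(C(C)C)C(C)C)c2ccc(OC)c(OC)c2)c(OC)c1 | intermediate
21 | dimethyl (2R,4S,5R)-2-ArR-5-ArS-4-methyloxolane-3,3-dicarboxylate | COc1ccc([C@@H](O[Si](C(C)C)(C(C)C)C(C)C)[C@@H](C)Oc2ccc([C@H]3O[C@@H](c4ccc(O[C@@H](C)[C@@H](O[Si](C(C)C)(C(C)C)C(C)C)c5ccc(OC)c(OC)c5)c(OC)c4)[C@@H](C)C3(C(=O)OC)C(=O)OC)cc2OC)cc1OC | intermediate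
22 | methyl (2S,4S,5R)-2-ArR-5-ArS-4-methyloxolane-3-carboxylate, C3 epimers | COc1ccc([C@@H](O[Si](C(C)C)(C(C)C)C(C)C)[C@@H](C)Oc2ccc([C@H]3O[C@@H](c4ccc(O[C@@H](C)[C@@H](O[Si](C(C)C)(C(C)C)C(C)C)c5ccc(OC)c(OC)c5)c(OC)c4)[C@@H](C)C3C(=O)OC)cc2OC)cc1OC | intermediate
23 | methyl (2S,3S,4S,5R)-2-ArR-5-ArS-4-methyloxolane-3-carboxylate | COc1ccc([C@@H](O[Si](C(C)C)(C(C)C)C(C)C)[C@@H](C)Oc2ccc([C@H]3O[C@@H](c4ccc(O[C@@H](C)[C@@H](O[Si](C(C)C)(C(C)C)C(C)C)c5ccc(OC)c(OC)c5)c(OC)c4)[C@@H](C)[C@@H]3C(=O)OC)cc2OC)cc1OC | intermediate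
24 | [(2S,3R,4S,5R)-2-ArR-5-ArS-4-methyloxolan-3-yl]methanol | COc1ccc([C@@H](O[Si](C(C)C)(C(C)C)C(C)C)[C@@H](C)Oc2ccc([C@H]3O[C@@H](c4ccc(O[C@@H](C)[C@@H](O[Si](C(C)C)(C(C)C)C(C)C)c5ccc(OC)c(OC)c5)c(OC)c4)[C@@H](C)[C@@H]3CO)cc2OC)cc1OC | intermediate
25 | [(2S,3R,4S,5R)-2-ArR-5-ArS-4-methyloxolan-3-yl]methyl methanesulfonate | COc1ccc([C@@H](O[Si](C(C)C)(C(C)C)C(C)C)[C@@H](C)Oc2ccc([C@H]3O[C@@H](c4ccc(O[C@@H](C)[C@@H](O[Si](C(C)C)(C(C)C)C(C)C)c5ccc(OC)c(OC)c5)c(OC)c4)[C@@H](C)[C@@H]3COS(C)(=O)=O)cc2OC)cc1OC | intermediate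
26 | (2S,3S,4S,5R)-2-ArR-5-ArS-3,4-dimethyloxolane | COc1ccc([C@@H](O[Si](C(C)C)(C(C)C)C(C)C)[C@@H](C)Oc2ccc([C@H]3O[C@@H](c4ccc(O[C@@H](C)[C@@H](O[Si](C(C)C)(C(C)C)C(C)C)c5ccc(OC)c(OC)c5)c(OC)c4)[C@@H](C)[C@@H]3C)cc2OC)cc1OC | intermediate
27 | (1R,2R)-1-(3,4-dimethoxyphenyl)-2-{4-[(2S,3S,4S,5R)-5-(4-{[(1S,2S)-1-(3,4-dimethoxyphenyl)-1-hydroxypropan-2-yl]oxy}-3-methoxyphenyl)-3,4-dimethyloxolan-2-yl]-2-methoxyphenoxy}propan-1-ol | COc1ccc([C@@H](O)[C@@H](C)Oc2ccc([C@H]3O[C@@H](c4ccc(O[C@@H](C)[C@@H](O)c5ccc(OC)c(OC)c5)c(OC)c4)[C@@H](C)[C@@H]3C)cc2OC)cc1OC | target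

## Step count and least certain steps

Total: 20 steps. Longest linear sequence: 14 steps (steps 7–13, 14, 15–20, from 1 and 11 to 27).

**Step 14 (key step).** The most likely failure is ionization at the donor carbon of 20 running ahead of capture by the aldehyde. The para-alkoxy group of ring C makes that benzylic cation easy to reach, which would erode the configuration at C5 and with it the 4,5-cis relationship. Lewis-acid loss of a benzylic silyl ether, or epimerization of the product at C2/C5 on prolonged exposure, are the next risks.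

**Step 13.** The most likely failures are poor facial selectivity or slow carbene transfer to a 1,2-disubstituted, electron-rich alkene, and copper-promoted opening of the product cyclopropane.

Fallback, from 16 and 10, returning at 26. It uses amine-catalysed conjugate addition and ring closure, whose sense of induction is predictable, and carries the future C4 methyl as an acyloxymethyl group:
- 16 is lithiated with n-BuLi to the aryllithium ArS–Li F1 and formylated with DMF to ArS–CHO F2.
- Wittig homologation with Ph3P=CHCHO gives the (E)-enal 3-ArS-prop-2-enal F3.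
- Dimethyl bromomalonate, (S)-α,α-diphenylprolinol trimethylsilyl ether and 2,6-lutidine should give dimethyl (2S,3R)-2-ArS-3-formylcyclopropane-1,1-dicarboxylate F4.
- NaBH4 at −20 °C gives the 3-hydroxymethyl cyclopropane F5, which is pivaloylated at once (PivCl, pyridine) to the 3-(pivaloyloxymethyl) cyclopropane F6, before it can lactonize.
- Annulation of F6 with 10 under the conditions of step 14 gives the 4-(pivaloyloxymethyl) analogue of 21, F7.
- Krapcho dealkoxycarbonylation gives the C3-epimeric monoesters F8, and NaOMe equilibration the trans,trans monoester F9.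
- LiAlH4 reduces the ester and cleaves the pivalate together, giving the 3,4-bis(hydroxymethyl)oxolane F10.
- MsCl/Et3N gives the bis-mesylate F11, and LiEt3BH reduces both mesylates to methyl groups, giving 26.

**Step 15.** The most likely failure is loss of the silyl ethers, or ring opening by β-elimination of the transient ester enolate, in wet DMSO with chloride at 150 °C.

Fallback, from 21, returning at 22: one ester is saponified (LiOH, THF/MeOH/H2O) to the malonic half-acid 3-carboxy-3-methoxycarbonyl oxolane F12. After acidification, F12 is decarboxylated by warming in toluene at about 100 °C without halide to give 22.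

**Step 4 (and step 10).** The most likely failure is poor diastereofacial selectivity, if the 2-methoxyphenoxy group chelates and pulls the reduction toward the erythro isomer.

Fallback, from 6 (or 14), returning at 7 (or 15): the reduction is put under catalyst control by transfer hydrogenation with RuCl(p-cymene)[(S,S)-TsDPEN] for 6, and the (R,R) catalyst for 14, in HCO2H/Et3N. The aryl-directed hydride delivery is expected to match the substrate's own preference. No new compound is involved.

## Further compounds

F1 | step 13 | ArS–Li, aryllithium from 16 | COc1ccc([C@H](O[Si](C(C)C)(C(C)C)C(C)C)[C@H](C)Oc2ccc([Li])cc2OC)cc1OC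
F2 | step 13 | ArS–CHO, enantiomer of 10 | COc1ccc([C@H](O[Si](C(C)C)(C(C)C)C(C)C)[C@H](C)Oc2ccc(C=O)cc2OC)cc1OC
F3 | step 13 | (2E)-3-ArS-prop-2-enal | COc1ccc([C@H](O[Si](C(C)C)(C(C)C)C(C)C)[C@H](C)Oc2ccc(/C=C/C=O)cc2OC)cc1OC
F4 | step 13 | dimethyl (2S,3R)-2-ArS-3-formylcyclopropane-1,1-dicarboxylate | COC(=O)C1(C(=O)OC)[C@H](C=O)[C@H]1c1ccc(O[C@@H](C)[C@@H](O[Si](C(C)C)(C(C)C)C(C)C)c2ccc(OC)c(OC)c2)c(OC)c1
F5 | step 13 | dimethyl (2S,3R)-2-ArS-3-(hydroxymethyl)cyclopropane-1,1-dicarboxylate | COC(=O)C1(C(=O)OC)[C@H](CO)[C@H]1c1ccc(O[C@@H](C)[C@@H](O[Si](C(C)C)(C(C)C)C(C)C)c2ccc(OC)c(OC)c2)c(OC)c1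
F6 | step 13 | dimethyl (2S,3R)-2-ArS-3-(pivaloyloxymethyl)cyclopropane-1,1-dicarboxylate | COC(=O)C1(C(=O)OC)[C@H](COC(=O)C(C)(C)C)[C@H]1c1ccc(O[C@@H](C)[C@@H](O[Si](C(C)C)(C(C)C)C(C)C)c2ccc(OC)c(OC)c2)c(OC)c1
F7 | step 13 | 4-(pivaloyloxymethyl) analogue of 21 | COc1ccc([C@@H](O[Si](C(C)C)(C(C)C)C(C)C)[C@@H](C)Oc2ccc([C@H]3O[C@@H](c4ccc(O[C@@H](C)[C@@H](O[Si](C(C)C)(C(C)C)C(C)C)c5ccc(OC)c(OC)c5)c(OC)c4)[C@@H](COC(=O)C(C)(C)C)C3(C(=O)OC)C(=O)OC)cc2OC)cc1OC
F8 | step 13 | 4-(pivaloyloxymethyl) analogue of 22, C3 epimers | COc1ccc([C@@H](O[Si](C(C)C)(C(C)C)C(C)C)[C@@H](C)Oc2ccc([C@H]3O[C@@H](c4ccc(O[C@@H](C)[C@@H](O[Si](C(C)C)(C(C)C)C(C)C)c5ccc(OC)c(OC)c5)c(OC)c4)[C@@H](COC(=O)C(C)(C)C)C3C(=O)OC)cc2OC)cc1OC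
F9 | step 13 | 4-(pivaloyloxymethyl) analogue of 23 | COc1ccc([C@@H](O[Si](C(C)C)(C(C)C)C(C)C)[C@@H](C)Oc2ccc([C@H]3O[C@@H](c4ccc(O[C@@H](C)[C@@H](O[Si](C(C)C)(C(C)C)C(C)C)c5ccc(OC)c(OC)c5)c(OC)c4)[C@@H](COC(=O)C(C)(C)C)[C@@H]3C(=O)OC)cc2OC)cc1OC
F10 | step 13 | 2-ArR-5-ArS-3,4-bis(hydroxymethyl)oxolane, ring configuration of 24 | COc1ccc([C@@H](O[Si](C(C)C)(C(C)C)C(C)C)[C@@H](C)Oc2ccc([C@H]3O[C@@H](c4ccc(O[C@@H](C)[C@@H](O[Si](C(C)C)(C(C)C)C(C)C)c5ccc(OC)c(OC)c5)c(OC)c4)[C@@H](CO)[C@@H]3CO)cc2OC)cc1OC
F11 | step 13 | bis(methanesulfonate) of F10 | COc1ccc([C@@H](O[Si](C(C)C)(C(C)C)C(C)C)[C@@H](C)Oc2ccc([C@H]3O[C@@H](c4ccc(O[C@@H](C)[C@@H](O[Si](C(C)C)(C(C)C)C(C)C)c5ccc(OC)c(OC)c5)c(OC)c4)[C@@H](COS(C)(=O)=O)[C@@H]3COS(C)(=O)=O)cc2OC)cc1OC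
F12 | step 15 | (2R,4S,5R)-2-ArR-5-ArS-3-(methoxycarbonyl)-4-methyloxolane-3-carboxylic acid, C3 unassigned | COc1ccc([C@@H](O[Si](C(C)C)(C(C)C)C(C)C)[C@@H](C)Oc2ccc([C@H]3O[C@@H](c4ccc(O[C@@H](C)[C@@H](O[Si](C(C)C)(C(C)C)C(C)C)c5ccc(OC)c(OC)c5)c(OC)c4)[C@@H](C)C3(C(=O)O)C(=O)OC)cc2OC)cc1OC
F0 | step 4 | none | none
A1 | alternative 1 | (1S,2S,3E)-1-(4-{[(1S,2S)-1-(tert-butyldimethylsilyloxy)-1-(3,4-dimethoxyphenyl)propan-2-yl]oxy}-3-methoxyphenyl)pent-3-ene-1,2-diol | COc1ccc([C@H](O[Si](C)(C)C(C)(C)C)[C@H](C)Oc2ccc([C@H](O)[C@@H](O)/C=C/C)cc2OC)cc1OC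
A2 | alternative 1 | 4-{[(1R,2R)-1-(tert-butyldimethylsilyloxy)-1-(3,4-dimethoxyphenyl)propan-2-yl]oxy}-3-methoxybenzaldehyde | COc1ccc([C@@H](O[Si](C)(C)C(C)(C)C)[C@@H](C)Oc2ccc(C=O)cc2OC)cc1OC
A3 | alternative 1 | 2,5-cis-diaryl-3-methyloxolane-4-carbaldehyde, formyl cis to the C5 aryl and trans to the C3 methyl, both arms silylated | COc1ccc([C@@H](O[Si](C)(C)C(C)(C)C)[C@@H](C)Oc2ccc([C@H]3O[C@@H](c4ccc(O[C@@H](C)[C@@H](O[Si](C)(C)C(C)(C)C)c5ccc(OC)c(OC)c5)c(OC)c4)[C@@H](C=O)[C@@H]3C)cc2OC)cc1OC
A4 | alternative 2 | 2,6-cis-diaryl-3-methyl-5-diazo-oxan-4-one, methyl trans to the C2 aryl (the aryl with the (7R,8R) arm), both arms silylated | COc1ccc([C@@H](O[Si](C)(C)C(C)(C)C)[C@@H](C)Oc2ccc([C@H]3O[C@@H](c4ccc(O[C@@H](C)[C@@H](O[Si](C)(C)C(C)(C)C)c5ccc(OC)c(OC)c5)c(OC)c4)C(=[N+]=[N-])C(=O)[C@@H]3C)cc2OC)cc1OC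
A5 | alternative 2 | methyl 2,5-cis-diaryl-3-methyloxolane-4-carboxylate, ester cis to the C5 aryl and trans to the C3 methyl, both arms silylated | COc1ccc([C@@H](O[Si](C)(C)C(C)(C)C)[C@@H](C)Oc2ccc([C@H]3O[C@@H](c4ccc(O[C@@H](C)[C@@H](O[Si](C)(C)C(C)(C)C)c5ccc(OC)c(OC)c5)c(OC)c4)[C@@H](C(=O)OC)[C@@H]3C)cc2OC)cc1OC
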